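The target is cut between the ketone carbon C1, which sits on the 4-hydroxy-3,5-dimethoxyphenyl ring, and the aryloxy-bearing stereocentre C2. The key step exploits the 1,3-relationship of the C1 oxygen and the C3 hydroxyl around O-substituted C2, a glycolate aldol retron with C1 as carbinol and C3 as imide carbonyl. An Evans syn aldol of the Z boron enolate of an N-(aryloxyacetyl)oxazolidinone, which already carries the vanillate ring on oxygen, with 4-O-benzylsyringaldehyde joins both aryl halves and sets C2 under auxiliary control in one operation. Reductive removal of the auxiliary, chemoselective benzylic oxidation and hydrogenolysis then deliver the (S)-ketone.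

Key step: step 2

Remark: the chain atoms are called C1 (ketone carbon), C2 (O-aryl methine, S in the target) and C3 (CH2OH); compounds 2 and 4 are taken as catalogue items.

Step 1
Reactants: 1 methyl vanillate (methyl 4-hydroxy-3-methoxybenzoate); 2 (R)-4-benzyl-3-(chloroacetyl)-1,3-oxazolidin-2-one
Product: 3 methyl 4-{2-[(4R)-4-benzyl-2-oxo-1,3-oxazolidin-3-yl]-2-oxoethoxy}-3-methoxybenzoate
Conditions: K2CO3 (1.5 equiv), NaI (0.1 equiv), MeCN, rt → 50 °C
Reagents that add atoms: none
Why: Williamson ether synthesis: the phenoxide of 1 should displace the halide of the alpha-halo imide 2 by SN2 (iodide catalysis of Finkelstein type), which is much faster than attack at the imide carbonyl, and the auxiliary stereocentre is not involved.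

Step 2
Reactants: 3 methyl 4-{2-[(4R)-4-benzyl-2-oxo-1,3-oxazolidin-3-yl]-2-oxoethoxy}-3-methoxybenzoate; 4 4-(benzyloxy)-3,5-dimethoxybenzaldehyde
Product: 7 (4R)-4-benzyl-3-{(2R,3S)-3-[4-(benzyloxy)-3,5-dimethoxyphenyl]-3-hydroxy-2-[2-methoxy-4-(methoxycarbonyl)phenoxy]propanoyl}-1,3-oxazolidin-2-one, via Z dibutylboron enolate 5 (not isolated), via dibutylboron aldolate 6 (not isolated)
Conditions: Bu2BOTf (1.2 equiv), Et3N (1.5 equiv), CH2Cl2, 0 °C; then 4, −78 °C → 0 °C; pH 7 phosphate buffer, MeOH, 30% H2O2, 0 °C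
Reagents that add atoms: none
Why: Soft enolisation of imide 3 with Bu2BOTf/Et3N should give only the Z(O) dibutylboron enolate 5, which adds to aldehyde 4 through a closed six-membered Zimmerman–Traxler chair with boron bound to the aldehyde oxygen and the aryl group equatorial (Evans syn aldol; the closest known reaction type is the boron aldol of N-(alkoxyacetyl)- and N-(aryloxyacetyl)oxazolidinones with aromatic aldehydes). No ring is closed. C2 is controlled by the (R)-benzyl group of the auxiliary, because in the dipole-minimised transition state the aldehyde reaches the enolate face remote from the benzyl group, giving the 2R centre that is named S once the imide carbonyl has become CH2OH (a change of priorities only), while the new C1 carbinol centre (3S in the propanoyl name) follows from the chair as the syn isomer and is erased later by oxidation. The step needs Z enolate geometry and high facial selectivity, and both are secured by the tight boron enolate, whose two free coordination sites are taken by enolate and aldehyde oxygen so that the aryloxy oxygen cannot chelate and open a competing pathway. Chemoselectivity is secured because the imide CH2 is the only enolisable position in either partner (the aryl methyl ester and aldehyde 4 have no alpha hydrogen).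

Step 3
Reactants: 7 (4R)-4-benzyl-3-{(2R,3S)-3-[4-(benzyloxy)-3,5-dimethoxyphenyl]-3-hydroxy-2-[2-methoxy-4-(methoxycarbonyl)phenoxy]propanoyl}-1,3-oxazolidin-2-one
Product: 9 4-{[(1S,2S)-1-[4-(benzyloxy)-3,5-dimethoxyphenyl]-1,3-dihydroxypropan-2-yl]oxy}-3-methoxybenzoic acid, via diol methyl ester 8 (not isolated)
Conditions: NaBH4 (4 equiv), THF/H2O 4:1, 0 °C → rt; then LiOH·H2O (4 equiv), MeOH, 40 °C; EtOAc wash of the basic phase (auxiliary), then 1 M HCl to pH 3, 0 °C
Reagents that add atoms: lithium hydroxide, [Li+].[OH-]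
Why: Reductive cleavage of the N-acyloxazolidinone: NaBH4 in wet THF should reduce the activated exocyclic imide carbonyl to the primary alcohol with release of the auxiliary while the benzoate ester survives, and LiOH then saponifies that ester in the same pot (ester hydrolysis); C2 is no longer alpha to a carbonyl and keeps its configuration.

Step 4
Reactants: 9 4-{[(1S,2S)-1-[4-(benzyloxy)-3,5-dimethoxyphenyl]-1,3-dihydroxypropan-2-yl]oxy}-3-methoxybenzoic acid
Product: 10 4-{[(2S)-1-[4-(benzyloxy)-3,5-dimethoxyphenyl]-3-hydroxy-1-oxopropan-2-yl]oxy}-3-methoxybenzoic acid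
Conditions: DDQ (1.3 equiv), 1,4-dioxane, rt → 60 °C, dark; filtration, silica gel (eluent with 1% AcOH)
Reagents that add atoms: none
Why: DDQ benzylic oxidation: hydride abstraction from the C1 carbinol C–H, assisted by the electron-rich trialkoxyphenyl ring, should give the aryl ketone while the primary C3 hydroxyl, the acid and the benzyl ether stay untouched, and the neutral to weakly acidic medium should leave the now enolisable C2 centre intact.

Step 5
Reactants: 10 4-{[(2S)-1-[4-(benzyloxy)-3,5-dimethoxyphenyl]-3-hydroxy-1-oxopropan-2-yl]oxy}-3-methoxybenzoic acid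
Product: 11 4-{[(2S)-3-hydroxy-1-(4-hydroxy-3,5-dimethoxyphenyl)-1-oxopropan-2-yl]oxy}-3-methoxybenzoic acid (CNP0507417.2)
Conditions: H2 (1 atm), 10% Pd/C, EtOAc/THF, rt, stopped as soon as 10 is consumed
Reagents that add atoms: none
Why: Hydrogenolysis of the aryl benzyl ether over Pd/C under neutral conditions at room temperature should free the phenol faster than the aryl ketone or the C2–O bond can react, and without base C2 should not epimerise.

Compound list
1 | methyl vanillate (methyl 4-hydroxy-3-methoxybenzoate) | COC(=O)c1ccc(O)c(OC)c1 | starting material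
2 | (R)-4-benzyl-3-(chloroacetyl)-1,3-oxazolidin-2-one | O=C(CCl)N1[C@H](Cc2ccccc2)COC1=O | starting material
3 | methyl 4-{2-[(4R)-4-benzyl-2-oxo-1,3-oxazolidin-3-yl]-2-oxoethoxy}-3-methoxybenzoate | COC(=O)c1ccc(OCC(=O)N2[C@H](Cc3ccccc3)COC2=O)c(OC)c1 | intermediate
4 | 4-(benzyloxy)-3,5-dimethoxybenzaldehyde (4-O-benzylsyringaldehyde) | COc1cc(C=O)cc(OC)c1OCc1ccccc1 | starting material
5 | Z dibutylboron enolate of 3, boron on the enolate oxygen, aryloxy group cis to O–B (not isolated) | CCCCB(CCCC)O/C(=C\Oc1ccc(cc1OC)C(=O)OC)N1[C@H](Cc2ccccc2)COC1=O | intermediate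
6 | dibutylboron aldolate, the O-dibutylboryl derivative of 7 at the C1 oxygen (not isolated) | COC(=O)c1ccc(O[C@@H](C(=O)N2[C@H](Cc3ccccc3)COC2=O)[C@@H](OB(CCCC)CCCC)c2cc(OC)c(OCc3ccccc3)c(OC)c2)c(OC)c1 | intermediate
7 | (4R)-4-benzyl-3-{(2R,3S)-3-[4-(benzyloxy)-3,5-dimethoxyphenyl]-3-hydroxy-2-[2-methoxy-4-(methoxycarbonyl)phenoxy]propanoyl}-1,3-oxazolidin-2-one | COC(=O)c1ccc(O[C@@H](C(=O)N2[C@H](Cc3ccccc3)COC2=O)[C@@H](O)c2cc(OC)c(OCc3ccccc3)c(OC)c2)c(OC)c1 | intermediate
8 | methyl 4-{[(1S,2S)-1-[4-(benzyloxy)-3,5-dimethoxyphenyl]-1,3-dihydroxypropan-2-yl]oxy}-3-methoxybenzoate (not isolated) | COC(=O)c1ccc(O[C@@H](CO)[C@@H](O)c2cc(OC)c(OCc3ccccc3)c(OC)c2)c(OC)c1 | intermediate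
9 | 4-{[(1S,2S)-1-[4-(benzyloxy)-3,5-dimethoxyphenyl]-1,3-dihydroxypropan-2-yl]oxy}-3-methoxybenzoic acid | COc1cc(C(=O)O)ccc1O[C@@H](CO)[C@@H](O)c1cc(OC)c(OCc2ccccc2)c(OC)c1 | intermediate
10 | 4-{[(2S)-1-[4-(benzyloxy)-3,5-dimethoxyphenyl]-3-hydroxy-1-oxopropan-2-yl]oxy}-3-methoxybenzoic acid | COc1cc(C(=O)O)ccc1O[C@@H](CO)C(=O)c1cc(OC)c(OCc2ccccc2)c(OC)c1 | intermediate
11 | 4-{[(2S)-3-hydroxy-1-(4-hydroxy-3,5-dimethoxyphenyl)-1-oxopropan-2-yl]oxy}-3-methoxybenzoic acid | COc1cc(C(=O)O)ccc1O[C@@H](CO)C(=O)c1cc(OC)c(O)c(OC)c1 | target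

Total step count: 5
Longest linear sequence: 5 steps (1 → 3 → 7 → 9 → 10 → 11)

Steps most likely to fail

Step 4 (chemoselective DDQ oxidation). Hydride abstraction from the C1 carbinol may be slow, because the 4-benzyloxy group lies between two methoxy groups and is twisted out of conjugation. Forcing the reaction may then start to oxidise the primary alcohol or the benzyl ether. The fallback sets out from 9 and comes back at 10; it replaces chemoselective oxidation by protection, oxidation and deprotection. The primary hydroxyl is silylated selectively (TBSCl, imidazole, DMF, 0 °C; brief K2CO3 in MeOH/H2O to free the acid from its silyl ester) to give 4-{[(1S,2S)-1-[4-(benzyloxy)-3,5-dimethoxyphenyl]-3-[(tert-butyldimethylsilyl)oxy]-1-hydroxypropan-2-yl]oxy}-3-methoxybenzoic acid F1. Dess–Martin periodinane (NaHCO3, CH2Cl2, 0 °C) oxidises the only free alcohol to the ketone 4-{[(2S)-1-[4-(benzyloxy)-3,5-dimethoxyphenyl]-3-[(tert-butyldimethylsilyl)oxy]-1-oxopropan-2-yl]oxy}-3-methoxybenzoic acid F2. HF·pyridine in THF at 0 °C removes the silyl group under acidic conditions and gives 10.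

Step 5 (hydrogenolysis next to the aryl ketone). Over-reduction of the aryl ketone to the carbinol, or hydrogenolytic cleavage of the C2–O aryl ether bond alpha to the ketone, may compete with debenzylation. The fallback sets out from 9 and comes back at 11; it reverses the order of the last two operations. Compound 9 is debenzylated while no ketone is present (H2, 10% Pd/C, EtOAc/MeOH, rt) to give 4-{[(1S,2S)-1,3-dihydroxy-1-(4-hydroxy-3,5-dimethoxyphenyl)propan-2-yl]oxy}-3-methoxybenzoic acid F3. DDQ (1.1 equiv, 1,4-dioxane, rt) then oxidises the para-hydroxybenzylic alcohol, which should react far more readily than its benzyl ether, directly to 11.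

Step 2 (auxiliary-controlled aldol). Conversion of the electron-rich aldehyde may be incomplete, facial selectivity may erode through open transition states, or the aldolate may undergo retro-aldol cleavage during oxidative work-up. The fallback sets out from 1 and comes back at 8. It forms the same C1–C2 bond by a crossed Claisen acylation at the ketone oxidation level and sets C2 by a catalyst-controlled reduction with dynamic kinetic resolution.
- Compound 1 is alkylated with methyl bromoacetate (K2CO3, acetone, reflux) to methyl 3-methoxy-4-(2-methoxy-2-oxoethoxy)benzoate F4.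
- The lithium enolate of F4 (LiN(SiMe3)2, 2.1 equiv, THF, −78 °C) is C-acylated with 4-(benzyloxy)-3,5-dimethoxybenzoyl chloride F5, made from the commercial acid with (COCl)2 and catalytic DMF. This gives the racemic, configurationally labile beta-keto ester methyl 4-{[1-[4-(benzyloxy)-3,5-dimethoxyphenyl]-3-methoxy-1,3-dioxopropan-2-yl]oxy}-3-methoxybenzoate F6.
- Noyori-type asymmetric transfer hydrogenation (RuCl[(R,R)-TsDPEN](p-cymene), HCO2H/Et3N 5:2, CH2Cl2, 30 °C) should give the syn hydroxy ester methyl (2R,3S)-3-[4-(benzyloxy)-3,5-dimethoxyphenyl]-3-hydroxy-2-[2-methoxy-4-(methoxycarbonyl)phenoxy]propanoate F7. The catalyst enantiomer is the one predicted by the usual aryl-ketone facial rule.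
- NaBH4 in THF/H2O should reduce the activated alpha-aryloxy ester of F7, but not the benzoate, to 8. Compound 8 is saponified in the same pot as in step 3.

Further compounds
F1 | step 4 | 4-{[(1S,2S)-1-[4-(benzyloxy)-3,5-dimethoxyphenyl]-3-[(tert-butyldimethylsilyl)oxy]-1-hydroxypropan-2-yl]oxy}-3-methoxybenzoic acid | COc1cc(C(=O)O)ccc1O[C@@H](CO[Si](C)(C)C(C)(C)C)[C@@H](O)c1cc(OC)c(OCc2ccccc2)c(OC)c1
F2 | step 4 | 4-{[(2S)-1-[4-(benzyloxy)-3,5-dimethoxyphenyl]-3-[(tert-butyldimethylsilyl)oxy]-1-oxopropan-2-yl]oxy}-3-methoxybenzoic acid | COc1cc(C(=O)O)ccc1O[C@@H](CO[Si](C)(C)C(C)(C)C)C(=O)c1cc(OC)c(OCc2ccccc2)c(OC)c1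
F3 | step 5 | 4-{[(1S,2S)-1,3-dihydroxy-1-(4-hydroxy-3,5-dimethoxyphenyl)propan-2-yl]oxy}-3-methoxybenzoic acid | COc1cc(C(=O)O)ccc1O[C@@H](CO)[C@@H](O)c1cc(OC)c(O)c(OC)c1
F4 | step 2 | methyl 3-methoxy-4-(2-methoxy-2-oxoethoxy)benzoate | COC(=O)COc1ccc(C(=O)OC)cc1OC
F5 | step 2 | 4-(benzyloxy)-3,5-dimethoxybenzoyl chloride | COc1cc(C(Cl)=O)cc(OC)c1OCc1ccccc1
F6 | step 2 | methyl 4-{[1-[4-(benzyloxy)-3,5-dimethoxyphenyl]-3-methoxy-1,3-dioxopropan-2-yl]oxy}-3-methoxybenzoate (racemic) | COC(=O)C(Oc1ccc(C(=O)OC)cc1OC)C(=O)c1cc(OC)c(OCc2ccccc2)c(OC)c1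
F7 | step 2 | methyl (2R,3S)-3-[4-(benzyloxy)-3,5-dimethoxyphenyl]-3-hydroxy-2-[2-methoxy-4-(methoxycarbonyl)phenoxy]propanoate | COC(=O)[C@H](Oc1ccc(C(=O)OC)cc1OC)[C@@H](O)c1cc(OC)c(OCc2ccccc2)c(OC)c1
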